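**Strategy.** Ring A is disconnected at C6–C7, C7–C8 and C4a–C8a. A Danheiser benzannulation between racemic 4-prenylcyclobut-2-enone and a prenyl-substituted triisopropylsiloxyalkyne assembles, in one thermal operation, the benzene ring with the C7 hydroxyl, the C8a oxygen and the C6 and C8 prenyl groups already in place, so no arene is ever prenylated. The feature exploited is the 1,3-dioxygenated ring A in which C8 (prenyl) sits between O–C7 and O–C8a and C6 carries the second prenyl. The free C4a–H of the product is then formylated without electrophilic halogen, the pyranone ring C is built as a chromone, and C2 is set by rhodium-catalysed asymmetric phenyl addition.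

Key step: step 7

Assumption: the (S)-configured biaryl bisphosphine–rhodium catalyst is taken to add phenyl to the chromone on the same enone face as with cyclohex-2-enone, which corresponds to 2S in the flavanone; if the sense proves opposite, the (R)-ligand is used.

**Step 1**
Reactants: 1 trimethylsilylacetylene; 2 prenyl bromide
Product: 4 trimethyl(5-methylhex-4-en-1-ynyl)silane, via alkynylmagnesium bromide 3 (not isolated)
Conditions: EtMgBr, THF, 0 → 40 °C; then CuBr·SMe2 (5 mol %), 2, THF, 0 → 50 °C
Reagents that add atoms: none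
Why: Copper-catalysed SN2 coupling of an alkynyl Grignard reagent with a primary allylic bromide should attack the unhindered CH2 terminus and give the linear skipped enyne, the silyl cap excluding double alkylation.

**Step 2**
Reactants: 4 trimethyl(5-methylhex-4-en-1-ynyl)silane
Product: 5 5-methylhex-4-en-1-yne
Conditions: K2CO3 (0.2 equiv), MeOH, 0 °C → rt; pentane extraction, careful distillation
Reagents that add atoms: none
Why: Base-catalysed methanolysis of the C(sp)–Si bond (protodesilylation) is mild enough to leave the skipped enyne unisomerised.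

**Step 3**
Reactants: 5 5-methylhex-4-en-1-yne
Product: 8 (5-methylhex-4-en-1-ynyloxy)triisopropylsilane, via lithium acetylide 6 (not isolated), via lithium ynolate 7 (not isolated)
Conditions: n-BuLi, THF, −78 °C; LiOOt-Bu [from t-BuOOH and LiN(SiMe3)2, THF, −78 °C], −78 → 0 °C; i-Pr3SiOTf, −78 → 0 °C
Reagents that add atoms: tert-butyl hydroperoxide, CC(C)(C)OO; triisopropylsilyl trifluoromethanesulfonate, CC(C)[Si](C(C)C)(C(C)C)OS(=O)(=O)C(F)(F)F
Why: Oxygen transfer from lithium tert-butyl peroxide to the lithium acetylide (acetylide oxidation) gives the ynolate, which the bulky silyl triflate should silylate on oxygen, the standard siloxyalkyne preparation.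

**Step 4**
Reactants: 9 5-methylhex-4-enoic acid
Product: 10 5-methylhex-4-enoyl chloride
Conditions: (COCl)2, DMF (cat.), CH2Cl2, 0 °C → rt; volatiles removed cold
Reagents that add atoms: oxalyl chloride, O=C(Cl)C(=O)Cl
Why: Acid chloride formation through the catalytic chloroiminium species proceeds at low temperature, where the trisubstituted alkene should be left alone.

**Step 5**
Reactants: 10 5-methylhex-4-enoyl chloride; 11 ethoxyacetylene
Product: 13 racemic 3-ethoxy-4-(3-methylbut-2-enyl)cyclobut-2-en-1-one, via prenylketene 12 (not isolated)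
Conditions: Et3N, 11 (3 equiv), Et2O, slow addition of 10, rt
Reagents that add atoms: none
Why: Dehydrochlorination gives the monoalkylketene, which undergoes the regiospecific thermal ketene–alkoxyalkyne [2+2] cycloaddition (alkyne CH carbon to ketene carbonyl carbon); the new sp3 centre is racemic and later becomes aromatic.

**Step 6**
Reactants: 13 racemic 3-ethoxy-4-(3-methylbut-2-enyl)cyclobut-2-en-1-one
Product: 15 racemic 4-(3-methylbut-2-enyl)cyclobut-2-en-1-one, via cyclobutenol 14 (not isolated)
Conditions: i-Bu2AlH, Et2O, −78 °C; then 1 M HCl (aq), THF, 0 °C; extracted into pentane, concentrated cold, used at once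
Reagents that add atoms: water, O
Why: 1,2-Reduction of the vinylogous ester followed by acid-mediated 1,3-carbonyl transposition (Stork–Danheiser type) should place the new carbonyl next to the prenyl-bearing sp3 carbon.

**Step 7**
Reactants: 15 racemic 4-(3-methylbut-2-enyl)cyclobut-2-en-1-one; 8 (5-methylhex-4-en-1-ynyloxy)triisopropylsilane
Product: 20 2,6-bis(3-methylbut-2-enyl)-3-(triisopropylsilyloxy)phenol, via vinylketene 16 (not isolated), via vinylcyclobutenone 17 (not isolated), via dienylketene 18 (not isolated), via cyclohexadienone 19 (not isolated)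
Conditions: 15 (1.3 equiv), 8 (1.0 equiv), degassed toluene, 80 °C then 110 °C, sealed tube
Reagents that add atoms: none
Why: Heating opens 15 by conrotatory 4π electrocyclic cleavage of its C1–C4 bond to the (E)-vinylketene 16, whose ketene C=C adds [2+2] to 8 (prenyl-bearing alkyne carbon to the ketene carbonyl carbon, forming C7–C8; siloxy carbon to the ketene α-carbon, forming C4a–C8a) to give 17, which opens in a second 4π step to dienylketene 18. Ring A is closed by thermal disrotatory 6π electrocyclisation of 18 (C6–C7 bond), and the resulting cyclohexadienone 19 tautomerises irreversibly to phenol 20. The closest known reaction type is the Danheiser benzannulation of cyclobutenones with triisopropylsiloxyalkynes, which gives resorcinol monosilyl ethers. No stereocentre is created, since the sp3 carbon of racemic 15 and that of 19 both end as aromatic C6. The step needs regioselectivity in the [2+2] event, secured by the polarisation of the ynol ether (the carbon remote from oxygen is the nucleophile), which forces the siloxy carbon meta to the new hydroxyl with the alkyne-derived prenyl between them. It also needs chemoselectivity for the alkyne over the two trisubstituted alkenes, secured by the far higher ketenophilicity of the electron-rich ynol ether.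

**Step 8**
Reactants: 20 2,6-bis(3-methylbut-2-enyl)-3-(triisopropylsilyloxy)phenol
Product: 21 [3-(methoxymethoxy)-2,4-bis(3-methylbut-2-enyl)phenoxy]triisopropylsilane
Conditions: NaH, MOMCl, THF/DMF, 0 °C → rt
Reagents that add atoms: chloromethyl methyl ether, COCCl
Why: O-Alkylation of the sodium phenoxide by the small, hard chloromethyl ether (Williamson-type acetal protection) should succeed even between two ortho prenyl groups and leaves the silyl ether intact.

**Step 9**
Reactants: 21 [3-(methoxymethoxy)-2,4-bis(3-methylbut-2-enyl)phenoxy]triisopropylsilane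
Product: 22 3-(methoxymethoxy)-2,4-bis(3-methylbut-2-enyl)phenol
Conditions: Bu4NF, THF, 0 °C; aq. NH4Cl
Reagents that add atoms: none
Why: Fluoride-induced cleavage of the aryl silyl ether is driven by Si–F bond formation, and the acetal and the alkenes are inert to fluoride.

**Step 10**
Reactants: 22 3-(methoxymethoxy)-2,4-bis(3-methylbut-2-enyl)phenol
Product: 23 2-hydroxy-4-(methoxymethoxy)-3,5-bis(3-methylbut-2-enyl)benzaldehyde
Conditions: MgCl2 (anhydrous), Et3N, (CH2O)n, MeCN, reflux; aq. NH4Cl
Reagents that add atoms: paraformaldehyde (as formaldehyde), C=O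
Why: Magnesium phenoxide-directed ortho-formylation (Casnati–Skattebøl) delivers formaldehyde within the chelate to C4a, the only free ortho position, and a second formaldehyde oxidises the benzylic alkoxide by hydride transfer, so no electrophile that could attack the prenyl alkenes is present.

**Step 11**
Reactants: 23 2-hydroxy-4-(methoxymethoxy)-3,5-bis(3-methylbut-2-enyl)benzaldehyde; 24 ethynylmagnesium bromide
Product: 25 racemic 2-(1-hydroxyprop-2-yn-1-yl)-5-(methoxymethoxy)-4,6-bis(3-methylbut-2-enyl)phenol
Conditions: 24 (3 equiv, 0.5 M in THF), THF, 0 °C → rt; aq. NH4Cl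
Reagents that add atoms: none
Why: Grignard 1,2-addition to the aldehyde after deprotonation of the phenol by the first equivalent gives the carbinol, whose racemic centre is removed by oxidation in the next step.

**Step 12**
Reactants: 25 racemic 2-(1-hydroxyprop-2-yn-1-yl)-5-(methoxymethoxy)-4,6-bis(3-methylbut-2-enyl)phenol
Product: 27 7-(methoxymethoxy)-6,8-bis(3-methylbut-2-enyl)-4H-chromen-4-one, via ynone 26 (not isolated)
Conditions: MnO2 (activated, excess), CH2Cl2, rt; filtration; K2CO3 (cat.), acetone, rt
Reagents that add atoms: none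
Why: Chemoselective MnO2 oxidation of the benzylic–propargylic alcohol gives the o-hydroxyaryl ynone, and base-catalysed 6-endo-dig oxa-Michael addition of the phenoxide to the unsubstituted alkyne terminus closes ring C as the chromone.

**Step 13**
Reactants: 27 7-(methoxymethoxy)-6,8-bis(3-methylbut-2-enyl)-4H-chromen-4-one; 28 phenylboronic acid
Product: 29 (2S)-7-(methoxymethoxy)-6,8-bis(3-methylbut-2-enyl)-2-phenylchroman-4-one
Conditions: [Rh(OH)(cod)]2 (2.5 mol %; cod = cycloocta-1,5-diene), (S)-MeO-F12-BIPHEP [(S)-2,2′-bis[bis(3,4,5-trifluorophenyl)phosphino]-6,6′-dimethoxy-1,1′-biphenyl, 5.5 mol %], 28 (3 equiv), toluene/H2O, 30 °C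
Reagents that add atoms: none
Why: Rhodium-catalysed asymmetric 1,4-addition of an arylboronic acid to a chromone (Hayashi–Miyaura reaction) transfers phenyl to C2 on the enone face left open by the (S)-ligand, setting C2 as S, and the base-free aqueous conditions protonate the rhodium enolate without retro-oxa-Michael ring opening.

**Step 14**
Reactants: 29 (2S)-7-(methoxymethoxy)-6,8-bis(3-methylbut-2-enyl)-2-phenylchroman-4-one
Product: 30 (2S)-7-hydroxy-6,8-bis(3-methylbut-2-enyl)-2-phenylchroman-4-one (7-hydroxy-6,8-diprenylflavanone)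
Conditions: HCl (1.25 M in MeOH), MeOH, rt
Reagents that add atoms: none
Why: Acid-catalysed acetal exchange removes the methoxymethyl group under conditions too mild to open ring C at C2 or to cyclise the prenyl groups onto the liberated phenol.

**Compound list**

1 | trimethylsilylacetylene | C#C[Si](C)(C)C | starting material
2 | prenyl bromide (1-bromo-3-methylbut-2-ene) | CC(C)=CCBr | starting material
3 | [(trimethylsilyl)ethynyl]magnesium bromide (formed in the flask) | C[Si](C)(C)C#C[Mg]Br | intermediate
4 | trimethyl(5-methylhex-4-en-1-ynyl)silane | CC(C)=CCC#C[Si](C)(C)C | intermediate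
5 | 5-methylhex-4-en-1-yne | CC(C)=CCC#C | intermediate
6 | lithium 5-methylhex-4-en-1-yn-1-ide (formed in the flask) | [Li+].[C-]#CCC=C(C)C | intermediate
7 | lithium 5-methylhex-4-en-1-yn-1-olate (formed in the flask) | [Li+].[O-]C#CCC=C(C)C | intermediate
8 | (5-methylhex-4-en-1-ynyloxy)triisopropylsilane | CC(C)=CCC#CO[Si](C(C)C)(C(C)C)C(C)C | intermediate
9 | 5-methylhex-4-enoic acid | CC(C)=CCCC(=O)O | starting material
10 | 5-methylhex-4-enoyl chloride | CC(C)=CCCC(=O)Cl | intermediate
11 | ethoxyacetylene | CCOC#C | starting material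
12 | prenylketene, 5-methylhexa-1,4-dien-1-one (formed in the flask) | CC(C)=CCC=C=O | intermediate
13 | racemic 3-ethoxy-4-(3-methylbut-2-enyl)cyclobut-2-en-1-one | CCOC1=CC(=O)C1CC=C(C)C | intermediate
14 | 3-ethoxy-4-(3-methylbut-2-enyl)cyclobut-2-en-1-ol, racemic diastereomer mixture (formed in the flask) | CCOC1=CC(O)C1CC=C(C)C | intermediate
15 | racemic 4-(3-methylbut-2-enyl)cyclobut-2-en-1-one | O=C1C=CC1CC=C(C)C | intermediate
16 | (3E)-7-methylocta-1,3,6-trien-1-one (formed in the flask) | O=C=C/C=C/CC=C(C)C | intermediate
17 | racemic 2-(3-methylbut-2-enyl)-4-[(1E)-5-methylhexa-1,4-dienyl]-3-(triisopropylsilyloxy)cyclobut-2-en-1-one (formed in the flask) | O=C1C(CC=C(C)C)=C(O[Si](C(C)C)(C(C)C)C(C)C)C1/C=C/CC=C(C)C | intermediate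
18 | (3E,5E)-9-methyl-2-(3-methylbut-2-enyl)-3-(triisopropylsilyloxy)deca-1,3,5,8-tetraen-1-one, the isomer able to cyclise (formed in the flask) | O=C=C(CC=C(C)C)/C(O[Si](C(C)C)(C(C)C)C(C)C)=C\C=C\CC=C(C)C | intermediate
19 | racemic 2,6-bis(3-methylbut-2-enyl)-3-(triisopropylsilyloxy)cyclohexa-2,4-dien-1-one (formed in the flask) | O=C1C(CC=C(C)C)=C(O[Si](C(C)C)(C(C)C)C(C)C)C=CC1CC=C(C)C | intermediate
20 | 2,6-bis(3-methylbut-2-enyl)-3-(triisopropylsilyloxy)phenol | CC(C)=CCc1ccc(O[Si](C(C)C)(C(C)C)C(C)C)c(CC=C(C)C)c1O | intermediate
21 | [3-(methoxymethoxy)-2,4-bis(3-methylbut-2-enyl)phenoxy]triisopropylsilane | CC(C)=CCc1ccc(O[Si](C(C)C)(C(C)C)C(C)C)c(CC=C(C)C)c1OCOC | intermediate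
22 | 3-(methoxymethoxy)-2,4-bis(3-methylbut-2-enyl)phenol | CC(C)=CCc1ccc(O)c(CC=C(C)C)c1OCOC | intermediate
23 | 2-hydroxy-4-(methoxymethoxy)-3,5-bis(3-methylbut-2-enyl)benzaldehyde | CC(C)=CCc1cc(C=O)c(O)c(CC=C(C)C)c1OCOC | intermediate
24 | ethynylmagnesium bromide | C#C[Mg]Br | starting material
25 | racemic 2-(1-hydroxyprop-2-yn-1-yl)-5-(methoxymethoxy)-4,6-bis(3-methylbut-2-enyl)phenol | CC(C)=CCc1cc(C(O)C#C)c(O)c(CC=C(C)C)c1OCOC | intermediate
26 | 1-[2-hydroxy-4-(methoxymethoxy)-3,5-bis(3-methylbut-2-enyl)phenyl]prop-2-yn-1-one (formed in the flask) | CC(C)=CCc1cc(C(=O)C#C)c(O)c(CC=C(C)C)c1OCOC | intermediate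
27 | 7-(methoxymethoxy)-6,8-bis(3-methylbut-2-enyl)-4H-chromen-4-one | CC(C)=CCc1cc2c(c(CC=C(C)C)c1OCOC)OC=CC2=O | intermediate
28 | phenylboronic acid | OB(O)c1ccccc1 | starting material
29 | (2S)-7-(methoxymethoxy)-6,8-bis(3-methylbut-2-enyl)-2-phenylchroman-4-one | CC(C)=CCc1cc2c(c(CC=C(C)C)c1OCOC)O[C@H](c1ccccc1)CC2=O | intermediate
30 | (2S)-7-hydroxy-6,8-bis(3-methylbut-2-enyl)-2-phenylchroman-4-one | CC(C)=CCc1cc2c(c(CC=C(C)C)c1O)O[C@H](c1ccccc1)CC2=O | target

**Total step count:** 14 steps.

**Longest linear sequence:** 11 steps (steps 4, 5, 6, 7 and 8 to 14 from 9; the branch from 1 through steps 1, 2, 3, 7 and 8 to 14 is equally long).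

**Steps most likely to fail**

Step 7. The thermal ring opening of 15 is slow enough that polymerisation of this cyclobutenone, which is unsubstituted at C2 and C3, and acylation of the product phenol by the vinylketene may outrun the cycloaddition. The fallback is the diazo ketone variant of the same benzannulation, which makes the same vinylketene 16 at room temperature and never handles 15. It sets out from 5. Deprotonation with n-BuLi and addition to acetaldehyde (THF, −78 °C) should give racemic 7-methyloct-6-en-3-yn-2-ol F1. Trans-selective hydroalumination with NaAlH2(OCH2CH2OMe)2 (THF, 0 °C → rt) should give (3E)-7-methylocta-3,6-dien-2-ol F2, and MnO2 (CH2Cl2, rt) should give (3E)-7-methylocta-3,6-dien-2-one F3. Kinetic enolisation at the methyl group with LiN(SiMe3)2 (THF, −78 °C) and trifluoroacetylation with CF3CO2CH2CF3 give (5E)-1,1,1-trifluoro-9-methyldeca-5,8-diene-2,4-dione F4. Without isolation, MsN3, Et3N and H2O in MeCN convert it by detrifluoroacetylative diazo transfer into (3E)-1-diazo-7-methylocta-3,6-dien-2-one F5. Irradiation of F5 with 8 (300 nm, ClCH2CH2Cl, rt, then 80 °C) triggers a photochemical Wolff rearrangement to 16, which then follows the same cascade through 17, 18 and 19. The route is rejoined at 20.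

Step 13. Phenyl transfer to the electron-rich 7-alkoxychromone may be slow with the chiral complex, and enantiopurity may be eroded by poor facial discrimination or by reversible ring opening of the product. The fallback separates bond formation from stereocontrol and sets out from 27. Ligand-free [Rh(OH)(cod)]2 with 28 (dioxane/H2O, 60 °C) should give racemic 7-(methoxymethoxy)-6,8-bis(3-methylbut-2-enyl)-2-phenylchroman-4-one F6. A kinetic resolution by Noyori transfer hydrogenation (RuCl(p-cymene)[(R,R)-TsDPEN], HCO2H/Et3N, rt) is expected to reduce the (2R)-enantiomer to (2R,4R)-7-(methoxymethoxy)-6,8-bis(3-methylbut-2-enyl)-2-phenylchroman-4-ol F7 and leave the (2S)-ketone. Chromatography separates the two, at the cost of half the material, and the route is rejoined at 29.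

Step 3. Oxygen transfer from the peroxide to the acetylide may be incomplete, and the basic medium may deprotonate the doubly activated CH2 of the skipped enyne and isomerise it. The fallback generates the same ynolate without an acetylide and sets out from 9. Alkylation of the carboxylate (EtI, K2CO3, DMF, rt; acid-free to avoid lactonisation) should give ethyl 5-methylhex-4-enoate F8. Two rounds of enolisation and bromination (LiN(i-Pr)2, then BrCF2CF2Br, THF, −78 °C) should give ethyl 2,2-dibromo-5-methylhex-4-enoate F9. Treatment with t-BuLi (4 equiv, THF, −78 → 0 °C) effects double lithium–bromine exchange and loss of ethoxide to give ynolate 7. Silylation with i-Pr3SiOTf as in step 3 rejoins the route at 8.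

**Further compounds**

F1 | step 7 | racemic 7-methyloct-6-en-3-yn-2-ol | CC(O)C#CCC=C(C)C
F2 | step 7 | racemic (3E)-7-methylocta-3,6-dien-2-ol | CC(O)/C=C/CC=C(C)C
F3 | step 7 | (3E)-7-methylocta-3,6-dien-2-one | CC(=O)/C=C/CC=C(C)C
F4 | step 7 | (5E)-1,1,1-trifluoro-9-methyldeca-5,8-diene-2,4-dione | O=C(CC(=O)C(F)(F)F)/C=C/CC=C(C)C
F5 | step 7 | (3E)-1-diazo-7-methylocta-3,6-dien-2-one | [N-]=[N+]=CC(=O)/C=C/CC=C(C)C
F6 | step 13 | racemic 7-(methoxymethoxy)-6,8-bis(3-methylbut-2-enyl)-2-phenylchroman-4-one | CC(C)=CCc1cc2c(c(CC=C(C)C)c1OCOC)OC(c1ccccc1)CC2=O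
F7 | step 13 | (2R,4R)-7-(methoxymethoxy)-6,8-bis(3-methylbut-2-enyl)-2-phenylchroman-4-ol | CC(C)=CCc1cc2c(c(CC=C(C)C)c1OCOC)O[C@@H](c1ccccc1)C[C@H]2O
F8 | step 3 | ethyl 5-methylhex-4-enoate | CCOC(=O)CCC=C(C)C
F9 | step 3 | ethyl 2,2-dibromo-5-methylhex-4-enoate | CCOC(=O)C(Br)(Br)CC=C(C)C
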